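**Strategy**

Everything rests on disconnecting the two C–C bonds from C4 of the lactone ring (O1, C2, C3, C4, C5) to C7, the benzylic carbon of the 3,4-dimethoxybenzyl arm, and to C5. C4 is a methine bearing only carbon neighbours (C3, C5, C7), the pattern left when a carbenoid carbon on boron accepts one migrating group and then migrates itself. In one flask the (+)-sparteine-lithiated carbamate of mono-silylated propane-1,3-diol captures 3,4-dimethoxybenzyl-Bpin (C4–C7, C4 configuration) and chloromethyllithium inserts C5 into the C4–B bond. The precursor is thus an achiral O-silyl hydroxypropyl carbamate; oxidation, lactonisation, trans C3 benzylation and debenzylation finish the target.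

Key step: step 3

Assumption: 3-(tert-butyldimethylsilyloxy)propan-1-ol (1) and 3-(benzyloxy)-4-methoxybenzyl alcohol (16) are taken as catalogue compounds; each is otherwise one or two routine steps from propane-1,3-diol or isovanillin.

Remark: the 4R series requires (+)-sparteine. With (−)-sparteine the pro-S hydrogen is removed and the same two 1,2-shifts would end in the (S)-boronic ester and the 4S lactone.

**Route**

Step 1
Reactants: 1 3-(tert-butyldimethylsilyloxy)propan-1-ol
Product: 2 3-(tert-butyldimethylsilyloxy)propyl N,N-diisopropylcarbamate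
Conditions: i-Pr2NCOCl, Et3N, CH2Cl2, reflux
Reagents that add atoms: N,N-diisopropylcarbamoyl chloride, CC(C)N(C(C)C)C(Cl)=O
Why: Carbamate formation by O-acylation of the free primary alcohol under amine base leaves the silyl ether untouched and installs the group that later directs lithiation and serves as the leaving group.

Step 2
Reactants: 3 3,4-dimethoxybenzyl chloride
Product: 4 2-(3,4-dimethoxybenzyl)-4,4,5,5-tetramethyl-1,3,2-dioxaborolane
Conditions: B2pin2, Pd(dba)2 (cat.), P(4-MeOC6H4)3, KOAc, toluene, 50 °C
Reagents that add atoms: bis(pinacolato)diboron, CC1(C)OB(OC1(C)C)B1OC(C)(C)C(C)(C)O1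
Why: Miyaura borylation, in which oxidative addition of the benzylic C–Cl bond to zerovalent palladium, acetate-assisted transmetallation with the diboron and reductive elimination give the benzylboronic ester while the aryl ethers are inert.

Step 3
Reactants: 2 3-(tert-butyldimethylsilyloxy)propyl N,N-diisopropylcarbamate; 4 2-(3,4-dimethoxybenzyl)-4,4,5,5-tetramethyl-1,3,2-dioxaborolane; 5 bromochloromethane
Product: 10 (R)-tert-butyl{4-(3,4-dimethoxyphenyl)-3-[(4,4,5,5-tetramethyl-1,3,2-dioxaborolan-2-yl)methyl]butoxy}dimethylsilane, via α-lithiated carbamate 6 (not isolated), via lithium boronate complex 7 (not isolated), via secondary boronic ester 8 (not isolated), via chloromethyl boronate complex 9 (not isolated)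
Conditions: s-BuLi, (+)-sparteine, Et2O, −78 °C; then 4, −78 °C → reflux; then 5, n-BuLi, −78 °C → rt (one flask)
Reagents that add atoms: none
Why: s-BuLi/(+)-sparteine removes the pro-R hydrogen of the OCH2 group of 2 to give the configurationally stable, carbamate-chelated lithio species 6, which attacks the boron of 4 with retention to give 7; on warming, the 3,4-dimethoxybenzyl group shifts from boron to carbon antiperiplanar to the departing carbamate (inversion), forming the C4–C7 bond and the C4 stereocentre in 8. Chloromethyllithium, generated from 5 and n-BuLi in the presence of 8, gives 9, in which C4 migrates to the CH2 carbon with retention as chloride leaves, forming the C4–C5 bond. The closest known reaction type is the sparteine-mediated lithiation–borylation of primary alkyl carbamates followed in the same flask by a Matteson homologation; no ring is closed. The C4 configuration is fixed by the ligand-controlled choice between the two enantiotopic hydrogens and is carried through two stereospecific 1,2-shifts, (+)-sparteine being the enantiomer that leads to (R)-10. The step needs a carbenoid that does not eliminate and clean migration of a single group: the silyloxy group sits γ to lithium and is a poor leaving group, the unhindered primary benzylic boronic ester migrates readily, and in 9 C4 is the only carbon substituent on boron able to shift onto the chloromethyl carbon.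

Step 4
Reactants: 10 (R)-tert-butyl{4-(3,4-dimethoxyphenyl)-3-[(4,4,5,5-tetramethyl-1,3,2-dioxaborolan-2-yl)methyl]butoxy}dimethylsilane
Product: 12 (R)-2-(3,4-dimethoxybenzyl)butane-1,4-diol, via hydroxy boronic ester 11 (not isolated)
Conditions: TsOH·H2O (cat.), MeOH, rt; then THF, aq. NaOH, 30% H2O2, 0 °C → rt
Reagents that add atoms: hydrogen peroxide, OO
Why: Acid-catalysed methanolysis cleaves the primary silyl ether while the pinacol boronic ester survives, and alkaline peroxide then oxidises the C5–B bond to C5–OH by 1,2-shift of carbon from boron to oxygen with retention, C4 taking no part in either event.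

Step 5
Reactants: 12 (R)-2-(3,4-dimethoxybenzyl)butane-1,4-diol
Product: 15 (R)-4-(3,4-dimethoxybenzyl)dihydrofuran-2(3H)-one, via hydroxy aldehyde 13 (not isolated), via lactol 14 (not isolated)
Conditions: TEMPO (cat.), PhI(OAc)2, CH2Cl2, rt
Reagents that add atoms: none
Why: In this TEMPO/PhI(OAc)2 oxidative lactonisation the oxoammonium species should oxidise the less hindered primary alcohol (two carbons from the C4 branch) faster than the β-branched C5 alcohol, aldehyde 13 closes to lactol 14, and a second oxidation gives the γ-lactone with C4 untouched.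

Step 6
Reactants: 16 3-(benzyloxy)-4-methoxybenzyl alcohol
Product: 17 3-(benzyloxy)-4-methoxybenzyl bromide
Conditions: PBr3, Et2O, 0 °C
Reagents that add atoms: phosphorus tribromide, BrP(Br)Br
Why: PBr3 converts the benzylic alcohol into the bromide by bromide displacement of the activated phosphite ester, conditions under which the aryl benzyl ether is stable; the bromide is used fresh.

Step 7
Reactants: 15 (R)-4-(3,4-dimethoxybenzyl)dihydrofuran-2(3H)-one; 17 3-(benzyloxy)-4-methoxybenzyl bromide
Product: 19 (3R,4R)-3-[3-(benzyloxy)-4-methoxybenzyl]-4-(3,4-dimethoxybenzyl)dihydrofuran-2(3H)-one, via lithium enolate 18 (not isolated)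
Conditions: LiN(SiMe3)2, THF, −78 °C; then 17, DMPU, −78 → −30 °C
Reagents that add atoms: none
Why: In this lactone enolate alkylation the bromide attacks enolate 18 on the ring face opposite the C4 arylmethyl group, which sets C3 trans to C4 (3R), and C4, being β to the carbonyl, cannot epimerise.

Step 8
Reactants: 19 (3R,4R)-3-[3-(benzyloxy)-4-methoxybenzyl]-4-(3,4-dimethoxybenzyl)dihydrofuran-2(3H)-one
Product: 20 prestegane A, (3R,4R)-4-(3,4-dimethoxybenzyl)-3-(3-hydroxy-4-methoxybenzyl)dihydrofuran-2(3H)-one
Conditions: H2 (1 atm), 10% Pd/C, EtOAc, rt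
Reagents that add atoms: none
Why: Catalytic hydrogenolysis cleaves the O-benzyl ether to the phenol and toluene while the lactone, the methyl ethers and both stereocentres are unaffected.

**Compound list**

1 | 3-(tert-butyldimethylsilyloxy)propan-1-ol | CC(C)(C)[Si](C)(C)OCCCO | starting material
2 | 3-(tert-butyldimethylsilyloxy)propyl N,N-diisopropylcarbamate | CC(C)N(C(C)C)C(=O)OCCCO[Si](C)(C)C(C)(C)C | intermediate
3 | 3,4-dimethoxybenzyl chloride | COc1ccc(CCl)cc1OC | starting material
4 | 2-(3,4-dimethoxybenzyl)-4,4,5,5-tetramethyl-1,3,2-dioxaborolane | COc1ccc(CB2OC(C)(C)C(C)(C)O2)cc1OC | intermediate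
5 | bromochloromethane | ClCBr | starting material
6 | (R)-3-(tert-butyldimethylsilyloxy)-1-lithiopropyl N,N-diisopropylcarbamate, as its (+)-sparteine complex (ligand not drawn) | [Li][C@H](CCO[Si](C)(C)C(C)(C)C)OC(=O)N(C(C)C)C(C)C | intermediate
7 | lithium boronate complex of 6 and 4: boron carries the pinacol unit, the 3,4-dimethoxybenzyl group and the (R)-carbamoyloxy carbon | [Li+].CC(C)N(C(C)C)C(=O)O[C@@H](CCO[Si](C)(C)C(C)(C)C)[B-]1(Cc2ccc(OC)c(OC)c2)OC(C)(C)C(C)(C)O1 | intermediate
8 | (R)-tert-butyl{4-(3,4-dimethoxyphenyl)-3-(4,4,5,5-tetramethyl-1,3,2-dioxaborolan-2-yl)butoxy}dimethylsilane | CC(C)(C)[Si](C)(C)OCC[C@@H](Cc1ccc(OC)c(OC)c1)B1OC(C)(C)C(C)(C)O1 | intermediate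
9 | lithium chloromethyl boronate complex of 8: boron carries the pinacol unit, CH2Cl and C4 | [Li+].CC(C)(C)[Si](C)(C)OCC[C@@H](Cc1ccc(OC)c(OC)c1)[B-]1(CCl)OC(C)(C)C(C)(C)O1 | intermediate
10 | (R)-tert-butyl{4-(3,4-dimethoxyphenyl)-3-[(4,4,5,5-tetramethyl-1,3,2-dioxaborolan-2-yl)methyl]butoxy}dimethylsilane | CC(C)(C)[Si](C)(C)OCC[C@@H](Cc1ccc(OC)c(OC)c1)CB1OC(C)(C)C(C)(C)O1 | intermediate
11 | (R)-4-(3,4-dimethoxyphenyl)-3-[(4,4,5,5-tetramethyl-1,3,2-dioxaborolan-2-yl)methyl]butan-1-ol | OCC[C@@H](Cc1ccc(OC)c(OC)c1)CB1OC(C)(C)C(C)(C)O1 | intermediate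
12 | (R)-2-(3,4-dimethoxybenzyl)butane-1,4-diol | OCC[C@@H](Cc1ccc(OC)c(OC)c1)CO | intermediate
13 | (R)-3-(3,4-dimethoxybenzyl)-4-hydroxybutanal | O=CC[C@@H](Cc1ccc(OC)c(OC)c1)CO | intermediate
14 | (4R)-4-(3,4-dimethoxybenzyl)tetrahydrofuran-2-ol, both anomers | OC1C[C@@H](Cc2ccc(OC)c(OC)c2)CO1 | intermediate
15 | (R)-4-(3,4-dimethoxybenzyl)dihydrofuran-2(3H)-one | O=C1C[C@@H](Cc2ccc(OC)c(OC)c2)CO1 | intermediate
16 | 3-(benzyloxy)-4-methoxybenzyl alcohol | COc1ccc(CO)cc1OCc1ccccc1 | starting material
17 | 3-(benzyloxy)-4-methoxybenzyl bromide | COc1ccc(CBr)cc1OCc1ccccc1 | intermediate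
18 | lithium enolate of 15, lithium (R)-4-(3,4-dimethoxybenzyl)-4,5-dihydrofuran-2-olate | [Li]OC1=C[C@@H](Cc2ccc(OC)c(OC)c2)CO1 | intermediate
19 | (3R,4R)-3-[3-(benzyloxy)-4-methoxybenzyl]-4-(3,4-dimethoxybenzyl)dihydrofuran-2(3H)-one | COc1ccc(C[C@H]2C(=O)OC[C@@H]2Cc2ccc(OC)c(OC)c2)cc1OCc1ccccc1 | intermediate
20 | prestegane A, (3R,4R)-4-(3,4-dimethoxybenzyl)-3-(3-hydroxy-4-methoxybenzyl)dihydrofuran-2(3H)-one | COc1ccc(C[C@H]2C(=O)OC[C@@H]2Cc2ccc(OC)c(OC)c2)cc1O | target

**Count**

Total steps: 8. Longest linear sequence: 6 steps (steps 1, 3, 4, 5, 7, 8).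

**Steps most likely to fail**

Step 3. The enantiotopic deprotonation may be incomplete. The benzyl shift in the pinacol boronate may be slow, so that the ate complex reverts or 6 removes a benzylic proton of 4 instead of adding to boron. Either process would lower conversion or enantiomeric purity, and chloromethyllithium still present during the second shift could insert a second CH2. The fallback sets C4 by auxiliary-controlled enolate alkylation instead; it sets out from 3 and comes back at 14.
- (R)-4-Benzyloxazolidin-2-one is N-acylated with pent-4-enoyl chloride (n-BuLi, THF, −78 °C) to (R)-4-benzyl-3-(pent-4-enoyl)oxazolidin-2-one F1.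
- The sodium enolate of F1 (NaN(SiMe3)2, THF, −78 °C) is alkylated with chloride 3 in the presence of Bu4NI, on the face away from the auxiliary benzyl group, to give (R)-4-benzyl-3-[(S)-2-(3,4-dimethoxybenzyl)pent-4-enoyl]oxazolidin-2-one F2.
- LiBH4 (THF, wet Et2O, 0 °C) releases the auxiliary and gives (S)-2-(3,4-dimethoxybenzyl)pent-4-en-1-ol F3.
- Lemieux–Johnson cleavage of the alkene (OsO4 cat., NaIO4, 2,6-lutidine, dioxane–water) gives hydroxy aldehyde 13 and its lactol 14, which is oxidised to 15 as in step 5.

Step 5. The oxidant may discriminate too weakly between the two primary alcohols, so that oxidation starting at the C5 hydroxyl gives the regioisomeric lactone alongside 15. The fallback fixes the regiochemistry by oxidising the C2 terminus before the C5 hydroxyl exists; it sets out from 11 and comes back at 14.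
- Step 4 is stopped after the methanolysis and 11 is isolated.
- Dess–Martin periodinane (NaHCO3, CH2Cl2) gives (R)-4-(3,4-dimethoxyphenyl)-3-[(4,4,5,5-tetramethyl-1,3,2-dioxaborolan-2-yl)methyl]butanal F4.
- NaBO3·4H2O (THF–water, rt) converts the C–B bond into the hydroxyl, and the product closes to lactol 14, which is oxidised to 15 with TEMPO/PhI(OAc)2.

Step 7. The alkylation may stall or run on to the dialkylated lactone through proton exchange between product and enolate, and the electron-rich benzylic bromide may decompose before it is captured. The fallback replaces the alkylation by an aldol addition and reductive removal of the benzylic hydroxyl; it sets out from 15 and 16 and comes back at 20, bypassing 19.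
- Alcohol 16 is oxidised (MnO2, CH2Cl2) to 3-(benzyloxy)-4-methoxybenzaldehyde F5.
- Enolate 18, made from 15 as in step 7, adds to F5 at −78 °C anti to the C4 substituent to give (3S,4R)-3-{[3-(benzyloxy)-4-methoxyphenyl](hydroxy)methyl}-4-(3,4-dimethoxybenzyl)dihydrofuran-2(3H)-one F6, as a mixture of carbinol epimers.
- Hydrogenolysis (H2, 10% Pd/C, AcOH, trace HClO4) removes both the benzylic hydroxyl and the O-benzyl group and gives 20 directly, the trans relationship having been set in the aldol step.

**Further compounds**

F1 | step 3 | (R)-4-benzyl-3-(pent-4-enoyl)oxazolidin-2-one | C=CCCC(=O)N1[C@H](Cc2ccccc2)COC1=O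
F2 | step 3 | (R)-4-benzyl-3-[(S)-2-(3,4-dimethoxybenzyl)pent-4-enoyl]oxazolidin-2-one | C=CC[C@@H](Cc1ccc(OC)c(OC)c1)C(=O)N1[C@H](Cc2ccccc2)COC1=O
F3 | step 3 | (S)-2-(3,4-dimethoxybenzyl)pent-4-en-1-ol | C=CC[C@@H](Cc1ccc(OC)c(OC)c1)CO
F4 | step 5 | (R)-4-(3,4-dimethoxyphenyl)-3-[(4,4,5,5-tetramethyl-1,3,2-dioxaborolan-2-yl)methyl]butanal | O=CC[C@@H](Cc1ccc(OC)c(OC)c1)CB1OC(C)(C)C(C)(C)O1
F5 | step 7 | 3-(benzyloxy)-4-methoxybenzaldehyde | COc1ccc(C=O)cc1OCc1ccccc1
F6 | step 7 | (3S,4R)-3-{[3-(benzyloxy)-4-methoxyphenyl](hydroxy)methyl}-4-(3,4-dimethoxybenzyl)dihydrofuran-2(3H)-one, mixture of carbinol epimers | COc1ccc(C(O)[C@H]2C(=O)OC[C@@H]2Cc2ccc(OC)c(OC)c2)cc1OCc1ccccc1
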